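**Counting unit.** One equivalent, as much E as the G charged, is the unit we count in, and Z counts in the same way.

| setting | violet | autumn | dusk | spring |
|---|---|---|---|---|
| G | 0.19 M | 0.29 M | 0.29 M | 0.29 M |
| E | 0.95 equiv | 0.950 equiv | 1.90 equiv | 3.80 equiv |
| Z | 0.145 M | 0.145 M | 0.145 M | 0.145 M |
| remark | run made earlier |  |  |  |
| time |  | 3.0 h | 3.0 h | 3.0 h |

violet run (percent of the G charged)

| time / min | L / % | X / % | G / % |
|---|---|---|---|
| 3.00 | 12.3 | 0.3 | 87.9 |
| 5.00 | 17.9 | 0.6 | 81.1 |
| 8.00 | 28.1 | 0.3 | 71.5 |
| 12.0 | 37.2 | 1.4 | 59.4 |
| 20.0 | 51.5 | 6.0 | 43.6 |
| 40.0 | 63.5 | 16.2 | 19.3 |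

(each reading ± 0.5 percentage points)

- which of these there is most of at the end, counted by the G in it, autumn (L / G / X)
- which of these there is most of at the end, counted by the G in it, dusk (L / G / X)
- which of these there is most of at the end, counted by the G in it, spring (L / G / X)
- how much there is at the end of the one of these that leads, in percent of the G charged: autumn
- how much there is at the end of the one of these that leads, in percent of the G charged: dusk
- how much there is at the end of the one of these that leads, in percent of the G charged: spring

- what was read earlier has a scatter of 0.5 percentage points, one standard deviation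

**What G does.** In the violet run, G reads 19.3% at 40.0 min, which gives a first-order constant of 0.0411 min⁻¹. If that holds, 0.0612% of G is left after 3.0 h, so L and X share the charge between them, and X leads when it passes 0.5 of it.

**The question turned round.** What must be true for X to lead? We assume that each X costs one E. In violet, X reads 1.4% at 12.0 min, far less than L at 37.2%, and we read this lag as a sign that Z takes a share of E. That is our guess: the runs hold no reading of Z. Counting one E for each Z charged, Z then costs 0.500 of the G charge in autumn, dusk and spring. So we carry the spare E, the E charged less the Z charged, both as fractions of the G charge. On this guess, for X to lead it must exceed 0.5. Autumn has 0.450, which falls short, so E is the limiting reagent there and we expect L near 55.0%. Dusk has 1.40 and spring 3.30, so we expect X to lead in both. Above one, the spare E sets no figure for X, so we give none.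

**The forecast.** It names L at 63% for autumn, X at 76% for dusk and X at 79% for spring. Its grounds differ from ours: “This suggests each step takes one E”. Our L for autumn, 55.0%, is lower than its figure.

**The flasks.** Autumn ends with L at 59.6%, dusk with X at 78.2% and spring with X at 95.2%. The forecast named each leader, and its spring figure is 16 percentage points too low.

    E → D (k = 0.0260 min⁻¹)
    E + Z → J (k = 0.330 M⁻¹ min⁻¹)
    G → L (k = 0.0420 min⁻¹)
    L + D → X (k = 0.310 M⁻¹ min⁻¹)
    2 D → Q (k = 0.220 M⁻¹ min⁻¹)

**What follows.** Autumn's X, 40.3%, stands below its spare E of 0.450, with 0.143% of the charged E still free at the end and 15% of its Z unspent, where we had counted none. Spring's spare E is 3.30, and at 0.430 h the half-life of L by the step from L + D to X is 0.25 h, short against the 3.0 h of the run. A neighbour of spring with 0.17 M of G, at the same 3.80 equiv of E, pays 0.853 equiv for Z, so its spare E is 2.95, above 0.5, and X should lead. It ends with X at 89.9% and L at 10.0%.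

The runs come from a simulation from invented constants, noise included.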